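The runs were generated by integration for substances that don't exist.

If each L that reacts takes one G and each D that goes on takes a second, the alpha run cannot finish, because its 1.80 G per L charged is less than the 2 this needs; yet at 8.00 min it reads L 0% and D 0%.

| setting | alpha | flask |
|---|---|---|
| L | 0.050 M (fed, over 40 s) | 0.050 M (fed, over 40 s) |
| G | 0.090 M | 0.0600 M |
| remark | run made earlier |  |
| time |  | 40 min |
| volume of the second phase over the first |  | 1.0 |

alpha run (percent of the L charged)

| time / min | D / % | L / % |
|---|---|---|
| 1.50 | 13 | 25 |
| 3.00 | 3 | 9 |
| 5.00 | 0 | 5 |
| 6.00 | 0 | 1 |
| 8.00 | 0 | 0 |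
| 10.0 | 0 | 1 |
| 12.0 | 2 | 0 |

(readings scatter by 1.5 percentage points)

1. the best time, 40 min at the latest, for D
2. the amount of D, in percent of the L charged, at that time

- in the second phase: G; everything else is in the first
- charges count per volume of the first phase; a concentration in a rate is the amount of a species over the volume of its own phase; every rate counts per litre of the first phase
- what was read earlier has a scatter of 1.5 percentage points, one standard deviation
- the earlier runs hold the two phases in the same ratio of volumes as the flask asked about

So we reckon that some D leaves without taking G, and we keep a balance. In the flask the allowance, G charged per L charged, is 1.20, and it has to pay for L consumed plus any second G. But that speaks of the end, and D may peak early: at 1.50 min alpha reads L 25% and D 13%, so about 62.0% reads as passed beyond both. We therefore look for the best time soon after the feed ends at 0.67 min. The forecast, saying that “D peaks when formation matches loss”, gives 16% at 1 min.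

The flask gives 17.8% at 0.922 min, within the forecast's margin.

    Z ⇌ G, rate k1*([Z] - [G]/K1) per volume of the first phase (partition coefficient = 0.660, kL = 0.0220 s⁻¹)
    L + Z → D (k = 0.780 M⁻¹ s⁻¹)
    Z + D → Q (k = 1.10 M⁻¹ s⁻¹)
    D → E (k = 0.0240 s⁻¹)

At 0.922 min, the best time of the flask, L stood at 60.3%. D's half-lives in the flask, 0.48 min towards Q at 0.485 min and 0.48 min towards E, are shorter than 40 min. By 40.0 min, with G at 0.0362% of its own charge and Z at 3.12 × 10⁻⁵ M, the allowance of the flask had gone as 92.2% of the L charged on L consumed and 27.6% on Q, with 7.8% of L left: G, though charged above L, was the limiting reagent.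

In a second flask, the same but with 0.013 M of L, the allowance is 4.62, above 2, so G can pay for every L and D. That flask ends with L 0%, Q 54.7% and E 45.3%, after a best D of 20.5%.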